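You ask which recipe gives more product than the others, and your hunch is that the catalyst is too slow to finish any of them.

the same everywhere: free catalyst 78 µM
- dusk: substrate 20 mM; partner 22.0 mM; time 2.5 min; a closed flask charged with all of it at once and left for 2.5 min
- spring: substrate 20 mM; partner 22.0 mM (fed, over 2.00 min); time 2.5 min; a stirred flask in which partner is dosed at a steady rate over 2.00 min without added volume, worked up at 2.5 min
- autumn: substrate 20 mM (fed, over 2.00 min); partner 22.0 mM; time 2.5 min; all but substrate at the start; substrate goes in evenly over 2.00 min, the run ends at 2.5 min
- dawn: substrate 20 mM; partner 22.0 mM; one stirred flow tank at steady state, fed with the mixture as stated, mean residence time 2.5 min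

    substrate + catalyst intermediate B → catalyst intermediate C (k1 = 1080 /M/s)
    partner + free catalyst ⇌ catalyst intermediate A (K2 = 23.9 /M, k2 = 99.6 /M/s)
    catalyst intermediate A ⇌ by-product + catalyst intermediate B (K3 = 0.00831 M, k3 = 21.0 /s)
    catalyst intermediate C → catalyst intermediate D (k4 = 5.56 /s)
    catalyst intermediate D → free catalyst + product (k5 = 6.04 /s)

- the stated concentrations are those of everything mixed, before any reaction; amounts are the same in each set-up
- the feed brings no volume worth counting
- run time (dusk): 2.5 min

1. the set-up with the highest amount of product at the outlet or at the end, in percent of the substrate put in ("none" if the first two lie within 2 percentage points) (dusk / spring / autumn / dawn / none)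
2. amount of product at the outlet or at the end, in percent of the substrate put in, dusk
3. amount of product at the outlet or at the end, in percent of the substrate put in, spring
4. amount of product at the outlet or at the end, in percent of the substrate put in, autumn
5. amount of product at the outlet or at the end, in percent of the substrate put in, dawn

1. My zero is the symmetric cycle: 5 catalyst forms with equal waits, each holding 20.0% of the catalyst.

2. At full charges and without by-product, free catalyst waits 0.547 s, counting the intermediate A that falls back. That wait grows as one over the partner fraction. Catalyst intermediate B waits 0.0463 s for substrate, and that wait grows as one over the substrate fraction.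

3. Adding the fixed waits of intermediates A, C and D gives 0.986 s. This is the cycle time: the seconds one catalyst needs per turn, here at full fractions of the charge and without by-product.

4. By this reckoning, at full charges, free catalyst holds 55.5%, above my zero, with the longest wait, so I take it as the resting state.

5. At that pace I reckon 59.3% of dusk's substrate as product in 2.5 min. But fractions fall. Suppose half of the substrate goes: the mean fractions are 0.750 for substrate and 0.773 for partner. The cycle is then 1.16 s, and my number for dusk is 50.3%, with by-product uncounted.

6. Spring starts with no partner, autumn with no substrate. Free catalyst's wait for partner is longer than catalyst intermediate B's wait for substrate, so I rank dusk over autumn over spring.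

7. The forecast reads dusk 45%, spring 32%, autumn 40.5%, dawn 37.5%, best dusk, on the grounds that “starving the partner-dependent entry step hurts spring most”. My dusk stands higher.

8. The simulation gives dusk 45.1%, spring 32.5%, autumn 40.3%, dawn 37.4%, best dusk.

Dusk is still moving at 2.50 min, with 54.9% of its substrate standing. Its product means a mean cycle of 1.30 s, longer than my 1.16 s. Ten times the time brings dusk to 98.2%, with substrate at 1.84% and partner at 10.7%. Spring reaches 98.0% by then, so the 13 percentage points between the two at 2.50 min has shrunk to 0.20 points.

The neighbour of dusk charged with 5.5 mM of partner starts with a quarter of dusk's partner charge. That makes its cycle at the start 2.63 s, and at that pace I reckon 22.3% of its substrate as product in 2.5 min. Simulated, that neighbour gives 15.4%.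

The constants belong to no real substance; the rest is arithmetic.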